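**Retrosynthetic overview**
1. Target 18 ⇐ silyl ether 17 ⇐ bromo-enynoic acid 16 by 5-exo-dig iodolactonisation; anti addition of O and I fixes the (E)-iodomethylidene in the final ring closure.
2. 16 ⇐ γ-hydroxybutenolide 15 (masked cis-formyl acid) by one-carbon alkyne homologation; 15 ⇐ 4-bromobutenolide 12 through its 2-silyloxyfuran 13. The lactone ring locks the bromine position and the cis geometry.
3. 12 ⇐ tetronic acid 11 ⇐ β-hydroxy-γ-lactone 10 ⇐ dihydroxylation/lactonisation of the α-vinyl aldol 8 (first ring closure).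
4. Key C3–C1' bond and the (R)-carbinol: Evans boron-dienolate aldol of N-crotonyl oxazolidinone 3 with butanal 4.
5. Ring order: γ-lactone formed (step 4), opened to the acyclic enyne acid (steps 8–9), re-closed by iodolactonisation (step 10).

Assumption: the SMILES is read as the (1'R)-alcohol with the (5E)-iodomethylidene, i.e. iodine cis to C4–Br and trans to the ring oxygen.

**Step 1**
Reactants: 1 (S)-4-benzyloxazolidin-2-one; 2 (E)-but-2-enoyl chloride (crotonyl chloride)
Product: 3 (S)-4-benzyl-3-[(E)-but-2-enoyl]oxazolidin-2-one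
Conditions: n-BuLi (1.0 equiv), THF, −78 °C; then 2, −78 → 0 °C
Reagents that add atoms: none
Why: Deprotonation with n-BuLi makes the carbamate nitrogen nucleophilic enough for clean N-acylation by the acid chloride (nucleophilic acyl substitution, standard Evans imide formation).

**Step 2**
Reactants: 3 (S)-4-benzyl-3-[(E)-but-2-enoyl]oxazolidin-2-one; 4 butanal
Product: 7 (4S)-4-benzyl-3-[(2S,3R)-2-ethenyl-3-hydroxyhexanoyl]oxazolidin-2-one, via boron dienolate 5 (not isolated), via boron aldolate 6 (not isolated)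
Conditions: Bu2BOTf (1.2 equiv), Et3N (1.4 equiv), CH2Cl2, −78 → 0 °C; 4, −78 → 0 °C; then pH 7 buffer, MeOH, 30% H2O2, 0 °C
Reagents that add atoms: none
Why: Evans syn-aldol reaction in which the (Z)-boron dienolate 5 reacts at its α-carbon through a closed Zimmerman–Traxler chair on the face away from the benzyl group, setting the (3R)-carbinol (d.r. typically >95:5) together with a 2S centre that is erased later.

**Step 3**
Reactants: 7 (4S)-4-benzyl-3-[(2S,3R)-2-ethenyl-3-hydroxyhexanoyl]oxazolidin-2-one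
Product: 8 (4S)-4-benzyl-3-[(2S,3R)-3-(tert-butyldimethylsilyloxy)-2-ethenylhexanoyl]oxazolidin-2-one
Conditions: TBSOTf, 2,6-lutidine, CH2Cl2, 0 °C
Reagents that add atoms: tert-butyldimethylsilyl triflate (TBSOTf), CC(C)(C)[Si](C)(C)OS(=O)(=O)C(F)(F)F
Why: O-silylation with a silyl triflate and a hindered base protects the secondary aldol hydroxyl without retro-aldol or migration of the β,γ-alkene.

**Step 4**
Reactants: 8 (4S)-4-benzyl-3-[(2S,3R)-3-(tert-butyldimethylsilyloxy)-2-ethenylhexanoyl]oxazolidin-2-one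
Product: 10 (3S)-3-[(1R)-1-(tert-butyldimethylsilyloxy)butyl]-4-hydroxydihydrofuran-2(3H)-one (both C4 epimers), via diol 9 (not isolated)
Conditions: OsO4 (2 mol %), NMO (1.5 equiv), acetone/H2O (8:1), rt; then Et3N (cat.), CH2Cl2, rt
Reagents that add atoms: N-methylmorpholine N-oxide (NMO), C[N+]1([O-])CCOCC1; water, O (both oxygens are delivered through catalytic OsO4)
Why: Upjohn dihydroxylation of the terminal alkene is followed by 5-exo translactonisation of the primary hydroxyl onto the activated imide carbonyl, which releases the auxiliary; the new C4 centre is uncontrolled and irrelevant because it is oxidised next.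

**Step 5**
Reactants: 10 (3S)-3-[(1R)-1-(tert-butyldimethylsilyloxy)butyl]-4-hydroxydihydrofuran-2(3H)-one
Product: 11 3-[(1R)-1-(tert-butyldimethylsilyloxy)butyl]-4-hydroxyfuran-2(5H)-one (tetronic acid)
Conditions: Dess–Martin periodinane (1.1 equiv), CH2Cl2, 0 °C → rt
Reagents that add atoms: none
Why: Dess–Martin oxidation of the secondary alcohol gives the β-keto lactone, which enolises fully to the tetronic acid under neutral conditions that leave the β-silyloxy group untouched; the C3 centre is deliberately erased.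

**Step 6**
Reactants: 11 3-[(1R)-1-(tert-butyldimethylsilyloxy)butyl]-4-hydroxyfuran-2(5H)-one
Product: 12 4-bromo-3-[(1R)-1-(tert-butyldimethylsilyloxy)butyl]furan-2(5H)-one
Conditions: (COBr)2 (1.2 equiv), DMF (cat.), CH2Cl2, 0 °C → rt
Reagents that add atoms: oxalyl bromide, BrC(=O)C(=O)Br
Why: Vilsmeier-type deoxybromination activates the vinylogous acid and bromide substitutes by addition–elimination at C4, the standard tetronic acid to 4-bromobutenolide conversion, so bromine is placed regiospecifically.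

**Step 7**
Reactants: 12 4-bromo-3-[(1R)-1-(tert-butyldimethylsilyloxy)butyl]furan-2(5H)-one
Product: 13 4-bromo-2-(tert-butyldimethylsilyloxy)-3-[(1R)-1-(tert-butyldimethylsilyloxy)butyl]furan
Conditions: TBSOTf (1.1 equiv), Et3N (1.5 equiv), CH2Cl2, −78 → 0 °C
Reagents that add atoms: tert-butyldimethylsilyl triflate (TBSOTf), CC(C)(C)[Si](C)(C)OS(=O)(=O)C(F)(F)F
Why: Soft enolisation (γ-deprotonation and O-silylation) of the butenolide gives the aromatic 2-silyloxyfuran, the usual activated form for functionalising C5.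

**Step 8**
Reactants: 13 4-bromo-2-(tert-butyldimethylsilyloxy)-3-[(1R)-1-(tert-butyldimethylsilyloxy)butyl]furan
Product: 15 4-bromo-5-hydroxy-3-[(1R)-1-(tert-butyldimethylsilyloxy)butyl]furan-2(5H)-one (both C5 epimers), via silyl ester 14 (not isolated)
Conditions: DMDO (1.1 equiv, acetone solution), CH2Cl2, −78 °C; then H2O/THF, rt
Reagents that add atoms: dimethyldioxirane (DMDO), CC1(C)OO1
Why: Electrophilic oxygen transfer to C5 of the silyloxyfuran opens the ring to the cis-formyl silyl ester 14 (oxidative furan ring-opening), and hydrolysis of the labile silyl ester lets the acid close onto the aldehyde as the γ-hydroxybutenolide while the secondary silyl ether survives.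

**Step 9**
Reactants: 15 4-bromo-5-hydroxy-3-[(1R)-1-(tert-butyldimethylsilyloxy)butyl]furan-2(5H)-one
Product: 16 (2E)-3-bromo-2-[(1R)-1-(tert-butyldimethylsilyloxy)butyl]pent-2-en-4-ynoic acid (ethynyl cis to CO2H)
Conditions: dimethyl (1-diazo-2-oxopropyl)phosphonate (1.5 equiv), K2CO3 (3 equiv), MeOH, 0 °C → rt
Reagents that add atoms: dimethyl (1-diazo-2-oxopropyl)phosphonate (Ohira–Bestmann reagent), CC(=O)C(=[N+]=[N-])P(=O)(OC)OC
Why: In base the pseudo-acid exists as the open formyl carboxylate, whose aldehyde undergoes Seyferth–Gilbert homologation (Ohira–Bestmann variant) to the terminal alkyne; the carboxylate shields the β-bromo alkene from methoxide and the cis geometry is inherited from the lactone, and the acid is freed on cold acidic work-up and used at once.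

**Step 10**
Reactants: 16 (2E)-3-bromo-2-[(1R)-1-(tert-butyldimethylsilyloxy)butyl]pent-2-en-4-ynoic acid
Product: 17 (5E)-4-bromo-3-[(1R)-1-(tert-butyldimethylsilyloxy)butyl]-5-(iodomethylidene)furan-2(5H)-one
Conditions: I2 (1.2 equiv), NaHCO3 (2 equiv), MeCN, 0 °C, dark
Reagents that add atoms: iodine, II
Why: 5-exo-dig iodolactonisation with Markovnikov attack of the carboxylate on the internal alkyne carbon and anti addition across the triple bond places iodine trans to the ring oxygen and cis to C4–Br, which is the required (E)-geometry under kinetic control.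

**Step 11**
Reactants: 17 (5E)-4-bromo-3-[(1R)-1-(tert-butyldimethylsilyloxy)butyl]-5-(iodomethylidene)furan-2(5H)-one
Product: 18 (5E)-4-bromo-3-[(1R)-1-hydroxybutyl]-5-(iodomethylidene)furan-2(5H)-one (CNP0231379.2)
Conditions: HF (48% aq.), MeCN, 0 °C → rt, dark
Reagents that add atoms: none
Why: Acidic fluoride desilylation cleaves the O–Si bond without base or nucleophile, so the enol lactone, the vinylogous acyl bromide, the (E)-vinyl iodide and the carbinol centre are untouched.

**Compound list**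
1 | (S)-4-benzyloxazolidin-2-one | O=C1N[C@@H](Cc2ccccc2)CO1 | starting material
2 | (E)-but-2-enoyl chloride (crotonyl chloride) | C/C=C/C(Cl)=O | starting material
3 | (S)-4-benzyl-3-[(E)-but-2-enoyl]oxazolidin-2-one | C/C=C/C(=O)N1[C@@H](Cc2ccccc2)COC1=O | intermediate
4 | butanal | CCCC=O | starting material
5 | dibutylboron (Z)-dienolate of 3 (not isolated) | C=C/C=C(\OB(CCCC)CCCC)N1[C@@H](Cc2ccccc2)COC1=O | intermediate
6 | dibutylboron aldolate of 7 (not isolated) | CCC[C@@H](OB(CCCC)CCCC)[C@H](C=C)C(=O)N1[C@@H](Cc2ccccc2)COC1=O | intermediate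
7 | (4S)-4-benzyl-3-[(2S,3R)-2-ethenyl-3-hydroxyhexanoyl]oxazolidin-2-one | CCC[C@@H](O)[C@H](C=C)C(=O)N1[C@@H](Cc2ccccc2)COC1=O | intermediate
8 | (4S)-4-benzyl-3-[(2S,3R)-3-(tert-butyldimethylsilyloxy)-2-ethenylhexanoyl]oxazolidin-2-one | CCC[C@@H](O[Si](C)(C)C(C)(C)C)[C@H](C=C)C(=O)N1[C@@H](Cc2ccccc2)COC1=O | intermediate
9 | (4S)-4-benzyl-3-[(2S,3R)-3-(tert-butyldimethylsilyloxy)-2-(1,2-dihydroxyethyl)hexanoyl]oxazolidin-2-one, both epimers at the new carbinol (not isolated) | CCC[C@@H](O[Si](C)(C)C(C)(C)C)[C@H](C(O)CO)C(=O)N1[C@@H](Cc2ccccc2)COC1=O | intermediate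
10 | (3S)-3-[(1R)-1-(tert-butyldimethylsilyloxy)butyl]-4-hydroxydihydrofuran-2(3H)-one, both C4 epimers | CCC[C@@H](O[Si](C)(C)C(C)(C)C)[C@H](C(O)CO1)C1=O | intermediate
11 | 3-[(1R)-1-(tert-butyldimethylsilyloxy)butyl]-4-hydroxyfuran-2(5H)-one | CCC[C@@H](O[Si](C)(C)C(C)(C)C)C1=C(O)COC1=O | intermediate
12 | 4-bromo-3-[(1R)-1-(tert-butyldimethylsilyloxy)butyl]furan-2(5H)-one | CCC[C@@H](O[Si](C)(C)C(C)(C)C)C1=C(Br)COC1=O | intermediate
13 | 4-bromo-2-(tert-butyldimethylsilyloxy)-3-[(1R)-1-(tert-butyldimethylsilyloxy)butyl]furan | CCC[C@@H](O[Si](C)(C)C(C)(C)C)c1c(Br)coc1O[Si](C)(C)C(C)(C)C | intermediate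
14 | tert-butyldimethylsilyl (2E)-3-bromo-2-[(1R)-1-(tert-butyldimethylsilyloxy)butyl]-4-oxobut-2-enoate, formyl cis to the ester (not isolated) | O=C/C(Br)=C(\C(=O)O[Si](C)(C)C(C)(C)C)[C@@H](CCC)O[Si](C)(C)C(C)(C)C | intermediate
15 | 4-bromo-5-hydroxy-3-[(1R)-1-(tert-butyldimethylsilyloxy)butyl]furan-2(5H)-one, both C5 epimers | CCC[C@@H](O[Si](C)(C)C(C)(C)C)C1=C(Br)C(O)OC1=O | intermediate
16 | (2E)-3-bromo-2-[(1R)-1-(tert-butyldimethylsilyloxy)butyl]pent-2-en-4-ynoic acid, ethynyl cis to CO2H | C#C/C(Br)=C(\C(=O)O)[C@@H](CCC)O[Si](C)(C)C(C)(C)C | intermediate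
17 | (5E)-4-bromo-3-[(1R)-1-(tert-butyldimethylsilyloxy)butyl]-5-(iodomethylidene)furan-2(5H)-one | CCC[C@@H](O[Si](C)(C)C(C)(C)C)C1=C(Br)/C(=C\I)OC1=O | intermediate
18 | (5E)-4-bromo-3-[(1R)-1-hydroxybutyl]-5-(iodomethylidene)furan-2(5H)-one | CCC[C@@H](O)C1=C(Br)/C(=C\I)OC1=O | target

**Step count and weak points**
Total steps: 11. Longest linear sequence: 11 steps (fully linear from 1).

Step 6 (bromination of the tetronic acid). The HBr released can strip the silyl ether or ionise C1' next to the electron-rich enol. The fallback sets out from 11: O-triflation (Tf2O, 2,6-lutidine, CH2Cl2, −78 °C) gives 3-[(1R)-1-(tert-butyldimethylsilyloxy)butyl]-4-(trifluoromethylsulfonyloxy)furan-2(5H)-one F1. LiBr in acetone at rt then exchanges the vinylogous acyl triflate for bromide by addition–elimination under non-acidic conditions, coming back at 12.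

Step 9 (alkyne homologation of the pseudo-acid). Ring-opening of 15 may be slow, methanol may add to the diazo-alkene stage, or the vinylogously acidic C1'–H of the open form may epimerise. The fallback sets out from 14, made from 13 as in step 8 but not hydrolysed. Its free aldehyde is homologated in aprotic medium by the Colvin rearrangement (Me3SiCHN2, LiN(i-Pr)2, THF, −78 → 0 °C) to tert-butyldimethylsilyl (2E)-3-bromo-2-[(1R)-1-(tert-butyldimethylsilyloxy)butyl]pent-2-en-4-ynoate F2. The silyl ester is then cleaved with K2CO3 in aqueous MeOH at 0 °C, coming back at 16.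

Step 10 (iodolactonisation). 6-endo closure to a 5-iodo-2-pyranone or iodine- and light-induced E→Z drift could intrude. The fallback sets out from 16: C-silylation of the alkyne (LiN(SiMe3)2, Me3SiCl, THF, −78 °C, aqueous work-up to free the acid) gives (2E)-3-bromo-2-[(1R)-1-(tert-butyldimethylsilyloxy)butyl]-5-(trimethylsilyl)pent-2-en-4-ynoic acid F3. With I2/NaHCO3 the β-silyl effect sends iodine to the silicon-bearing carbon and the carboxylate to the internal carbon (5-exo, anti), giving (5E)-4-bromo-3-[(1R)-1-(tert-butyldimethylsilyloxy)butyl]-5-[iodo(trimethylsilyl)methylidene]furan-2(5H)-one F4. Buffered fluoride (Bu4NF/AcOH, THF, 0 °C) then removes the C-silyl group with retention together with the O-silyl group, coming back at 18.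

**Further compounds**
F1 | step 6 | 3-[(1R)-1-(tert-butyldimethylsilyloxy)butyl]-4-(trifluoromethylsulfonyloxy)furan-2(5H)-one | CCC[C@@H](O[Si](C)(C)C(C)(C)C)C1=C(OS(=O)(=O)C(F)(F)F)COC1=O
F2 | step 9 | tert-butyldimethylsilyl (2E)-3-bromo-2-[(1R)-1-(tert-butyldimethylsilyloxy)butyl]pent-2-en-4-ynoate | C#C/C(Br)=C(\C(=O)O[Si](C)(C)C(C)(C)C)[C@@H](CCC)O[Si](C)(C)C(C)(C)C
F3 | step 10 | (2E)-3-bromo-2-[(1R)-1-(tert-butyldimethylsilyloxy)butyl]-5-(trimethylsilyl)pent-2-en-4-ynoic acid | C[Si](C)(C)C#C/C(Br)=C(\C(=O)O)[C@@H](CCC)O[Si](C)(C)C(C)(C)C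
F4 | step 10 | (5E)-4-bromo-3-[(1R)-1-(tert-butyldimethylsilyloxy)butyl]-5-[iodo(trimethylsilyl)methylidene]furan-2(5H)-one | CCC[C@@H](O[Si](C)(C)C(C)(C)C)C1=C(Br)/C(=C(\I)[Si](C)(C)C)OC1=O
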